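All runs stem from a simulated flask with made-up constants, noise included.

The ratio of E to everything else the charge became is what I follow, a selectivity factor that I assume falls as the charge of G rises.

| flask | G | temperature | remark | time |
|---|---|---|---|---|
| ochre | 0.070 M | 20 °C | run made earlier |  |
| violet | 0.11 M | 32 °C | run made earlier |  |
| west | 0.050 M | 40 °C |  | 2.5 d |
| north-east | 0.050 M | 25 °C |  | 2.5 d |
| south | 0.050 M |  | at 25 °C until 12 h, from then on at 40 °C | 2.5 d |

ochre run (percent of the G charged)

| time / d | E / % |
|---|---|
| 0.417 | 38.2 |
| 1.25 | 51.7 |
| 2.50 | 55.8 |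
| 3.00 | 54.4 |
| 6.00 | 55.0 |

violet run (percent of the G charged)

| time / h | E / % |
|---|---|
| 10.0 | 50.5 |
| 20.0 | 49.5 |
| 30.0 | 51.4 |
| 40.0 | 52.8 |
| 50.0 | 51.8 |

(readings scatter by 1 percentage point)

- G is a solid; its amount is given per volume of the solution
- at the start none of G is in solution
- in a conversion L counts as not yet reacted
- what has only dissolved of G counts as not reacted

* the best flask by amount of E, in percent of the G charged; "all alike" if 1.5 percentage points covers them all (west / north-east / south / all alike)
* amount of E at the end, in percent of the G charged, west
* amount of E at the end, in percent of the G charged, north-east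
* amount of E at the end, in percent of the G charged, south

The first rung is violet at 32 °C, which stands at 50.5% by 10.0 h, within the scatter of its mean plateau of 51.2%. Ochre at 20 °C takes longer: 38.2% at 0.417 d, 51.7% at 1.25 d, then flat at a mean of 55.1%. The last rung is the run itself. It lasts 2.5 d, about what ochre needed, and each asked flask is warmer than ochre. So I expect them all stopped at the end, and the question is one of shares, not of time.

I solve the ratio at both ends. At a very small charge I assume E takes the charge; at a large one I assume [E] stands still, so its share falls as one over the charge. Joined, the share of E is one over (one plus charge divided by the even charge), the charge of G at which E and the rest come out equal. As readings, ochre gives 0.0858 M and violet 0.115 M. For 0.050 M that means 63.2% to 69.8%. The two runs differ in charge and temperature together, so I cannot part these. I give all three flasks this band and call them all alike, trusting it least at 40 °C, which is warmer than either run.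

The forecast, above my band, says 85% for west, 88% for north-east and 85% for south, with north-east best, reading the plateaus as “equilibrium with solid G still present”.

The flasks give 57.6% in west, 62.2% in north-east and 50.3% in south, so north-east is best.

    J ⇌ L (K = 0.540, k = 0.00540 min⁻¹, Ea = 99.0 kJ mol⁻¹, ΔH = −79.0 kJ mol⁻¹)
    E ⇌ Z (K = 0.150, k = 0.00560 min⁻¹, Ea = 94.0 kJ mol⁻¹, ΔH = 58.0 kJ mol⁻¹)
    G ⇌ J, rate k3*(cs3 - [J]) while solid is left; crystals form when [J] > cs3 (solubility = 41.0 mM, k = 0.0110 min⁻¹)
    L → D (k = 6.40 × 10⁻⁴ min⁻¹, Ea = 107 kJ mol⁻¹)
    J → E (k = 0.00490 min⁻¹, Ea = 99.0 kJ mol⁻¹)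
    J + E → X (k = 0.0410 M⁻¹ min⁻¹, Ea = 73.0 kJ mol⁻¹)
    (constants at 25 °C)

North-east lies just under my band, at an even charge of 0.0823 M, while west and south lie further below it. The neighbour is north-east again with 0.20 M of G. The same two even charges give it 30.0% to 36.5%. That flask gives 38.0% of E, just above the band, and X, which holds two G, carries 51.7% of the charge.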